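Locants: lactone ring C1(=O)–O2–C3–C3a–C6a, tetrahydrofuran ring C3a–C4–O5–C6–C6a; syringyl group on C3, catechol on C6.
Feature: H3, H3a, H6a and H6 all lie on one face of the bicycle, so the ring C3a–C4–O5–C6–C6a is the cis-hydrogenation image of an aromatic furan fused to the lactone, and only C3 has to exist beforehand.
Cuts, in retrosynthetic order: the four C–H bonds at C3a, C4, C6 and C6a (furan hydrogenation); C6a–C3a and O5–C4 (carbenoid/alkyne cascade of a propargylic 2-diazo-3-oxo ester); O2–C1 (acylketene esterification); C3–C(alkyne) (alkynylation of silylated syringaldehyde).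
Forward order: the two aryl fragments are joined through the ester, one rhodium-catalysed operation closes first the lactone and then the furan, the furan is saturated to the tetrahydrofuran, and the three phenols are released last.
Stereochemistry: C3 comes from a catalytic enantioselective alkynylation; C3a, C6a and C6 come from hydrogen delivery to the furan face opposite the C3 aryl group.

Key step: step 9

Abbreviations: TBS = tert-butyldimethylsilyl; TBSO = tert-butyldimethylsilyloxy.

Assumption: the (S,S)-ProPhenol/Me2Zn catalyst is taken to deliver the alkynyl group to the Si face of the silylated syringaldehyde. The configuration of the carbinol is to be confirmed by Mosher ester analysis, and the (R,R)-ligand is used instead if the sense proves opposite.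

Remark on descriptors: the geometry at the carbinol carbon (later C3) is the same throughout. The descriptor reads R for the C-silylated carbinol (the silylated alkyne outranks the aryl group), S for the terminal alkyne and its esters, R for the furan-fused lactone (furan carbon C3a outranks the aryl group), and S again for the dihydro and tetrahydro compounds.

Step 1
Reactants: 1 syringaldehyde (4-hydroxy-3,5-dimethoxybenzaldehyde)
Product: 2 4-(TBSO)-3,5-dimethoxybenzaldehyde
Conditions: TBSCl (1.2 equiv), imidazole (2.5 equiv), DMF, rt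
Reagents that add atoms: tert-butyldimethylsilyl chloride (TBSCl), CC(C)(C)[Si](C)(C)Cl
Why: Imidazole-promoted O-silylation of a phenol, which leaves the aldehyde untouched and masks the acidic OH for the organozinc, diazo-transfer and carbenoid steps.

Step 2
Reactants: 2 4-(TBSO)-3,5-dimethoxybenzaldehyde; 3 trimethylsilylacetylene
Product: 5 (R)-1-[4-(TBSO)-3,5-dimethoxyphenyl]-3-(trimethylsilyl)prop-2-yn-1-ol, via zinc acetylide 4 (not isolated)
Conditions: (S,S)-ProPhenol (20 mol%), Me2Zn (3 equiv), Ph3P=O (40 mol%), toluene, 0 to 4 °C; aq. NH4Cl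
Reagents that add atoms: none
Why: Catalytic enantioselective alkynylation of an aryl aldehyde by a dinuclear zinc–ProPhenol complex, in which the alkynylzinc 4 formed from 3 and Me2Zn is delivered to one aldehyde face inside the chiral pocket and so sets the centre that becomes C3.

Step 3
Reactants: 5 (R)-1-[4-(TBSO)-3,5-dimethoxyphenyl]-3-(trimethylsilyl)prop-2-yn-1-ol
Product: 6 (S)-1-[4-(TBSO)-3,5-dimethoxyphenyl]prop-2-yn-1-ol
Conditions: AgNO3 (10 mol%), acetone/H2O, rt, dark
Reagents that add atoms: none
Why: Silver-catalysed protodesilylation of a 1-silylalkyne, which cleaves the C(sp)–Si bond selectively and should leave the aryl silyl ether and the carbinol configuration untouched.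

Step 4
Reactants: 7 protocatechuic acid (3,4-dihydroxybenzoic acid)
Product: 9 3,4-bis(TBSO)benzoic acid, via silyl ester 8 (not isolated)
Conditions: TBSCl (3.5 equiv), imidazole (7 equiv), DMF, rt; then AcOH/THF/H2O (3:1:1), rt
Reagents that add atoms: tert-butyldimethylsilyl chloride (TBSCl), CC(C)(C)[Si](C)(C)Cl
Why: Exhaustive silylation followed by selective hydrolysis of the silyl ester, which is far more labile towards aqueous acid than the two aryl silyl ethers.

Step 5
Reactants: 9 3,4-bis(TBSO)benzoic acid; 10 Meldrum's acid (2,2-dimethyl-1,3-dioxane-4,6-dione)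
Product: 11 5-{[3,4-bis(TBSO)phenyl](hydroxy)methylidene}-2,2-dimethyl-1,3-dioxane-4,6-dione (enol form of the 5-aroyl Meldrum's acid)
Conditions: DCC (1.1 equiv), DMAP (1.5 equiv), CH2Cl2, 0 °C to rt; cold dilute KHSO4 wash
Reagents that add atoms: none
Why: Carbodiimide/DMAP-mediated C-acylation of Meldrum's acid by a carboxylic acid, a standard entry to acyl Meldrum's acids, which rest as the chelated enol.

Step 6
Reactants: 11 aroyl Meldrum's acid (enol form); 6 (S)-1-[4-(TBSO)-3,5-dimethoxyphenyl]prop-2-yn-1-ol
Product: 13 (S)-1-[4-(TBSO)-3,5-dimethoxyphenyl]prop-2-yn-1-yl 3-[3,4-bis(TBSO)phenyl]-3-oxopropanoate, via aroylketene 12 (not isolated)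
Conditions: toluene, 95 °C (11 in slight excess)
Reagents that add atoms: none
Why: Thermal fragmentation of the acyl Meldrum's acid to an acylketene that is trapped by the secondary alcohol (acylketene esterification) under neutral conditions, so the propargylic C–O bond is never broken and its configuration is kept.

Step 7
Reactants: 13 (S)-propargylic aroylacetate
Product: 14 (S)-1-[4-(TBSO)-3,5-dimethoxyphenyl]prop-2-yn-1-yl 3-[3,4-bis(TBSO)phenyl]-2-diazo-3-oxopropanoate
Conditions: p-ABSA (1.2 equiv), Et3N (1.5 equiv), MeCN, 0 °C to rt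
Reagents that add atoms: 4-acetamidobenzenesulfonyl azide (p-ABSA), CC(=O)Nc1ccc(cc1)S(=O)(=O)N=[N+]=[N-]
Why: Regitz diazo transfer to the active methylene of a β-keto ester; the amine base is too weak to touch the propargylic C–H.

Step 8
Reactants: 14 (S)-propargylic 2-diazo-3-oxo ester
Product: 15 (3R)-6-[3,4-bis(TBSO)phenyl]-3-[4-(TBSO)-3,5-dimethoxyphenyl]-1H,3H-furo[3,4-c]furan-1-one
Conditions: Rh2(OAc)4 (2 mol%), dry benzene, 80 °C, slow addition of 14
Reagents that add atoms: none
Why: Rhodium-carbenoid/alkyne cascade known for propargyl 2-diazo-3-oxoalkanoates, in which the carbenoid at C6a adds to the proximal alkyne carbon (5-exo-dig, closes the lactone through C6a–C3a) and the resulting catalyst-bound vinyl carbenoid at C4 is captured by the aroyl oxygen (closes the furan through O5–C4), with the stereocentre a spectator.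

Step 9
Reactants: 15 (3R)-furan-fused lactone
Product: 17 (3S,3aS,6S,6aR)-6-[3,4-bis(TBSO)phenyl]-3-[4-(TBSO)-3,5-dimethoxyphenyl]tetrahydro-1H,3H-furo[3,4-c]furan-1-one, via dihydrofuran 16 (not isolated)
Conditions: 5% Rh/Al2O3, H2 (40 bar), EtOAc, rt; stopped after uptake of 2 equiv H2
Reagents that add atoms: none
Why: Heterogeneous cis-hydrogenation (Horiuti–Polanyi surface addition) of the furan ring: the nearly flat furanolactone 15 should adsorb on rhodium through the face that carries H3, because the syringyl group on C3, the only tetrahedral ring carbon, blocks the other face, and hydrogen is transferred first to C3a and C4 (giving the vinylogous carbonate 16) and then to the tetrasubstituted C6=C6a bond. The closest known reaction type is the all-cis hydrogenation of substituted furans, 3-furoates and diarylfurans of the lignan series to cis-tetrahydrofurans over Rh, together with the hydrogenation of γ-substituted butenolides anti to the γ-substituent. No ring is closed in this step; the aromatic furan ring O5/C4/C3a/C6a/C6 becomes the tetrahydrofuran ring, and four C–H bonds are formed (C3a, C4, C6, C6a) for two equivalents of H2. C3a is controlled by the adjacent C3 stereocentre (hydrogen enters anti to the aryl group, so H3a ends cis to H3); C6a is then fixed by the obligatory cis fusion of the two five-membered rings and by adsorption of 16 on the same open face, and C6 by syn addition across C6=C6a, so that H6 is cis to H6a. The step needs facial selectivity and chemoselectivity (furan before the arenes, no hydrogenolysis of the benzylic C3–O2 and C6–O5 bonds): the first is secured by the C3 substituent on a planar bicycle, the second by the bulky silyl ethers that keep the arenes off the surface, by Rh in place of Pd and by a neutral aprotic solvent. The product is the kinetic endo,endo isomer, so the reaction is stopped at the calculated uptake and the mixture is kept away from acid and base.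

Step 10
Reactants: 17 all-cis tris-TBS furofuranone
Product: 18 (3S,3aS,6S,6aR)-6-(3,4-dihydroxyphenyl)-3-(4-hydroxy-3,5-dimethoxyphenyl)tetrahydro-1H,3H-furo[3,4-c]furan-1-one (CNP0224550.1)
Conditions: TBAF (3.5 equiv), AcOH (4 equiv), THF, 0 °C; pH 7 phosphate buffer work-up
Reagents that add atoms: none
Why: Fluoride-mediated cleavage of the aryl silyl ethers buffered by acetic acid, so the phenols are released as ArOH and not as phenoxides, which should prevent quinone-methide opening at C3 or C6 and enolisation at C6a of the all-cis isomer.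

Compound list
1 | syringaldehyde (4-hydroxy-3,5-dimethoxybenzaldehyde) | COc1cc(C=O)cc(OC)c1O | starting material
2 | 4-[(tert-butyldimethylsilyl)oxy]-3,5-dimethoxybenzaldehyde | COc1cc(C=O)cc(OC)c1O[Si](C)(C)C(C)(C)C | intermediate
3 | trimethylsilylacetylene | C#C[Si](C)(C)C | starting material
4 | methyl[(trimethylsilyl)ethynyl]zinc | C[Zn]C#C[Si](C)(C)C | intermediate
5 | (R)-1-{4-[(tert-butyldimethylsilyl)oxy]-3,5-dimethoxyphenyl}-3-(trimethylsilyl)prop-2-yn-1-ol | COc1cc([C@@H](O)C#C[Si](C)(C)C)cc(OC)c1O[Si](C)(C)C(C)(C)C | intermediate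
6 | (S)-1-{4-[(tert-butyldimethylsilyl)oxy]-3,5-dimethoxyphenyl}prop-2-yn-1-ol | COc1cc([C@@H](O)C#C)cc(OC)c1O[Si](C)(C)C(C)(C)C | intermediate
7 | protocatechuic acid (3,4-dihydroxybenzoic acid) | O=C(O)c1ccc(O)c(O)c1 | starting material
8 | tert-butyldimethylsilyl 3,4-bis[(tert-butyldimethylsilyl)oxy]benzoate | CC(C)(C)[Si](C)(C)OC(=O)c1ccc(O[Si](C)(C)C(C)(C)C)c(O[Si](C)(C)C(C)(C)C)c1 | intermediate
9 | 3,4-bis[(tert-butyldimethylsilyl)oxy]benzoic acid | O=C(O)c1ccc(O[Si](C)(C)C(C)(C)C)c(O[Si](C)(C)C(C)(C)C)c1 | intermediate
10 | Meldrum's acid (2,2-dimethyl-1,3-dioxane-4,6-dione) | CC1(C)OC(=O)CC(=O)O1 | starting material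
11 | 5-({3,4-bis[(tert-butyldimethylsilyl)oxy]phenyl}(hydroxy)methylidene)-2,2-dimethyl-1,3-dioxane-4,6-dione (enol form of the 5-aroyl Meldrum's acid) | CC1(C)OC(=O)C(=C(O)c2ccc(O[Si](C)(C)C(C)(C)C)c(O[Si](C)(C)C(C)(C)C)c2)C(=O)O1 | intermediate
12 | {3,4-bis[(tert-butyldimethylsilyl)oxy]benzoyl}ketene | O=C=CC(=O)c1ccc(O[Si](C)(C)C(C)(C)C)c(O[Si](C)(C)C(C)(C)C)c1 | intermediate
13 | (S)-1-{4-[(tert-butyldimethylsilyl)oxy]-3,5-dimethoxyphenyl}prop-2-yn-1-yl 3-{3,4-bis[(tert-butyldimethylsilyl)oxy]phenyl}-3-oxopropanoate | COc1cc([C@@H](OC(=O)CC(=O)c2ccc(O[Si](C)(C)C(C)(C)C)c(O[Si](C)(C)C(C)(C)C)c2)C#C)cc(OC)c1O[Si](C)(C)C(C)(C)C | intermediate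
14 | (S)-1-{4-[(tert-butyldimethylsilyl)oxy]-3,5-dimethoxyphenyl}prop-2-yn-1-yl 3-{3,4-bis[(tert-butyldimethylsilyl)oxy]phenyl}-2-diazo-3-oxopropanoate | COc1cc([C@@H](OC(=O)C(=[N+]=[N-])C(=O)c2ccc(O[Si](C)(C)C(C)(C)C)c(O[Si](C)(C)C(C)(C)C)c2)C#C)cc(OC)c1O[Si](C)(C)C(C)(C)C | intermediate
15 | (3R)-6-{3,4-bis[(tert-butyldimethylsilyl)oxy]phenyl}-3-{4-[(tert-butyldimethylsilyl)oxy]-3,5-dimethoxyphenyl}-1H,3H-furo[3,4-c]furan-1-one | COc1cc([C@H]2OC(=O)c3c2coc3-c2ccc(O[Si](C)(C)C(C)(C)C)c(O[Si](C)(C)C(C)(C)C)c2)cc(OC)c1O[Si](C)(C)C(C)(C)C | intermediate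
16 | (3S,3aS)-6-{3,4-bis[(tert-butyldimethylsilyl)oxy]phenyl}-3-{4-[(tert-butyldimethylsilyl)oxy]-3,5-dimethoxyphenyl}-3a,4-dihydro-1H,3H-furo[3,4-c]furan-1-one (H3 and H3a cis) | COc1cc([C@H]2OC(=O)C3=C(c4ccc(O[Si](C)(C)C(C)(C)C)c(O[Si](C)(C)C(C)(C)C)c4)OC[C@H]32)cc(OC)c1O[Si](C)(C)C(C)(C)C | intermediate
17 | (3S,3aS,6S,6aR)-6-{3,4-bis[(tert-butyldimethylsilyl)oxy]phenyl}-3-{4-[(tert-butyldimethylsilyl)oxy]-3,5-dimethoxyphenyl}tetrahydro-1H,3H-furo[3,4-c]furan-1-one (H3, H3a, H6a, H6 all cis) | COc1cc([C@H]2OC(=O)[C@@H]3[C@H]2CO[C@@H]3c2ccc(O[Si](C)(C)C(C)(C)C)c(O[Si](C)(C)C(C)(C)C)c2)cc(OC)c1O[Si](C)(C)C(C)(C)C | intermediate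
18 | (3S,3aS,6S,6aR)-6-(3,4-dihydroxyphenyl)-3-(4-hydroxy-3,5-dimethoxyphenyl)tetrahydro-1H,3H-furo[3,4-c]furan-1-one (CNP0224550.1) | COc1cc([C@H]2OC(=O)[C@@H]3[C@H]2CO[C@@H]3c2ccc(O)c(O)c2)cc(OC)c1O | target

Total step count: 10.
Longest linear sequence: 8 steps (steps 1, 2, 3, 6, 7, 8, 9, 10, from syringaldehyde); the acid branch (steps 4 and 5) joins at step 6.

Steps most likely to fail, riskiest first

Step 9. The tetrasubstituted push–pull bond C6=C6a may refuse to take up hydrogen. Forcing the pressure may then start to saturate the arenes, cleave the benzylic C–O bonds, or let the half-reduced species leave and re-enter the surface with loss of facial control. The fallback sets out from 15 and comes back at 17, and splits the reduction into two mechanistically different stages. Compound 15 is hydrogenated only to the uptake of one equivalent (Rh/Al2O3, 1 bar H2, EtOAc), and the dihydrofuran 16, which already holds C3a, is isolated. Its cinnamate-like C6=C6a bond is then reduced by copper hydride conjugate reduction instead of on a surface (Cu(OAc)2 with 1,2-bis(diphenylphosphino)benzene and polymethylhydrosiloxane, t-BuOH, toluene, or stoichiometric [(Ph3P)CuH]6). Hydride should add to C6 from the open face that carries H3a, and protonation of the resulting enolate at C6a can only give the cis-fused lactone 17. The conditions are neutral and should leave the arenes and the benzylic C–O bonds alone. This fallback makes no compound outside the compound list (F0).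

Step 8. The carbenoid may be consumed by dimerisation or by attack on the electron-rich syringyl ring, because the ester must first rotate into its less populated conformer before the alkyne comes within reach. The fallback sets out from 11 and comes back at 15, bypassing 13 and 14; it builds the furan first by ionic chemistry and closes the lactone last. Methanolysis of 11 (MeOH, toluene, reflux) gives methyl 3-[3,4-bis(TBSO)phenyl]-3-oxopropanoate F1. Feist–Benary condensation with 1,3-dichloroacetone (pyridine, then acid-catalysed dehydration) gives methyl 2-[3,4-bis(TBSO)phenyl]-4-(chloromethyl)furan-3-carboxylate F2. Kornblum-type oxidation with N-methylmorpholine N-oxide in MeCN gives methyl 2-[3,4-bis(TBSO)phenyl]-4-formylfuran-3-carboxylate F3. The aryl donor is prepared from commercial 4-bromo-2,6-dimethoxyphenol: O-silylation gives (4-bromo-2,6-dimethoxyphenoxy)(tert-butyl)dimethylsilane F4, and bromine–lithium exchange with n-BuLi, B(OMe)3 and hydrolysis give [4-(TBSO)-3,5-dimethoxyphenyl]boronic acid F5. A catalytic enantioselective 1,2-addition of the boronic acid to the formyl group then sets C3, and the carbinol closes onto the neighbouring methyl ester in the same operation to give 15. The catalyst is of the kind that converts methyl 2-formylbenzoates into 3-arylphthalides, for example [RuCl2(p-cymene)]2 with a Me-BIPAM bisphosphoramidite. The ligand antipode is chosen by chiral HPLC comparison with material from the main route.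

Step 2. Enantioselectivity may be insufficient, or the facial sense opposite, with this hindered electron-rich aldehyde. The fallback sets out from 2 and comes back at 6, bypassing 5. Ethynylmagnesium bromide (THF, 0 °C) gives racemic 1-[4-(TBSO)-3,5-dimethoxyphenyl]prop-2-yn-1-ol F6. Kinetic resolution with immobilised Candida antarctica lipase B and vinyl acetate in a hydrocarbon/ether solvent should acetylate the (R)-enantiomer to (R)-1-[4-(TBSO)-3,5-dimethoxyphenyl]prop-2-yn-1-yl acetate F7. This follows the usual preference of this enzyme for the secondary alcohol enantiomer with the large aryl and the slim ethynyl group in these positions. The (S)-alcohol 6 is left behind and separated by chromatography; running the acylation slightly past half conversion should raise its enantiomeric purity.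

Further compounds
F0 | step 9 | none | none
F1 | step 8 | methyl 3-{3,4-bis[(tert-butyldimethylsilyl)oxy]phenyl}-3-oxopropanoate | COC(=O)CC(=O)c1ccc(O[Si](C)(C)C(C)(C)C)c(O[Si](C)(C)C(C)(C)C)c1
F2 | step 8 | methyl 2-{3,4-bis[(tert-butyldimethylsilyl)oxy]phenyl}-4-(chloromethyl)furan-3-carboxylate | COC(=O)c1c(CCl)coc1-c1ccc(O[Si](C)(C)C(C)(C)C)c(O[Si](C)(C)C(C)(C)C)c1
F3 | step 8 | methyl 2-{3,4-bis[(tert-butyldimethylsilyl)oxy]phenyl}-4-formylfuran-3-carboxylate | COC(=O)c1c(C=O)coc1-c1ccc(O[Si](C)(C)C(C)(C)C)c(O[Si](C)(C)C(C)(C)C)c1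
F4 | step 8 | (4-bromo-2,6-dimethoxyphenoxy)(tert-butyl)dimethylsilane | COc1cc(Br)cc(OC)c1O[Si](C)(C)C(C)(C)C
F5 | step 8 | {4-[(tert-butyldimethylsilyl)oxy]-3,5-dimethoxyphenyl}boronic acid | COc1cc(B(O)O)cc(OC)c1O[Si](C)(C)C(C)(C)C
F6 | step 2 | racemic 1-{4-[(tert-butyldimethylsilyl)oxy]-3,5-dimethoxyphenyl}prop-2-yn-1-ol | COc1cc(C(O)C#C)cc(OC)c1O[Si](C)(C)C(C)(C)C
F7 | step 2 | (R)-1-{4-[(tert-butyldimethylsilyl)oxy]-3,5-dimethoxyphenyl}prop-2-yn-1-yl acetate | COc1cc([C@H](OC(C)=O)C#C)cc(OC)c1O[Si](C)(C)C(C)(C)C
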